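Everything rests on cutting the pyrrolidine at C3–C4 and C5–N1. The N1–C2–C3 triad is grown on C8 of ring A of hispidulin as an N-tert-butanesulfinyl methyl ketimine, and C4–C5 arrives as a two-carbon 1,2-bis-electrophile. In one flask the aza-enolate carbon C3 is alkylated by 2-chloroethyl triflate, borohydride sets the benzylic C2 stereocentre under control of the sulfinyl sulfur, and the sulfinamide nitrogen closes the ring on the chloride. The step exploits the C–H acidity of C3 and the nucleophilicity of N1, the two atoms flanking the benzylic carbon on C8. Acid cleavage, N-methylation and hydrogenolysis finish the synthesis.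

Key step: step 5

Assumption: hispidulin (1) is taken as purchasable; because a benzylic amine ortho to a free phenol can epimerise by reversible ortho-quinone methide formation, the phenols stay benzylated until the last, neutral step.

Step 1
Reactants: 1 hispidulin
Product: 2 8-iodohispidulin
Conditions: N-iodosuccinimide, DMF, 0 °C to rt, dark
Reagents that add atoms: N-iodosuccinimide, O=C1CCC(=O)N1I
Why: Electrophilic aromatic iodination should go to C8, the only unsubstituted carbon of ring A, which is ortho to the 7-OH and para to the 5-OH, whereas ring B and C3 are deactivated by conjugation with the pyranone carbonyl.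

Step 2
Reactants: 2 8-iodohispidulin
Product: 3 5,7,4'-tri-O-benzyl-8-iodohispidulin
Conditions: BnBr, K2CO3, DMF, 70 °C
Reagents that add atoms: benzyl bromide, BrCc1ccccc1
Why: Williamson etherification of all three phenols, the hydrogen-bonded 5-OH needing the excess reagent and the heat, should proceed without C-alkylation because both nucleophilic ring carbons (C6, C8) are blocked.

Step 3
Reactants: 3 5,7,4'-tri-O-benzyl-8-iodohispidulin; 4 tributyl(1-ethoxyvinyl)stannane
Product: 6 8-acetyl-5,7,4'-tri-O-benzylhispidulin, via enol ether 5 (not isolated)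
Conditions: PdCl2(PPh3)2 (5 mol %), toluene, 100 °C; then 2 M aq. HCl, THF, rt
Reagents that add atoms: tributyl(1-ethoxyvinyl)stannane 4, CCCC[Sn](CCCC)(CCCC)C(=C)OCC; water, O
Why: Stille coupling (oxidative addition of the C8–I bond to zerovalent palladium formed in situ, transmetalation, reductive elimination) installs a masked acetyl group, and mild acid hydrolysis of the enol ether should release the methyl ketone that carries the future C2 and C3.

Step 4
Reactants: 6 8-acetyl-5,7,4'-tri-O-benzylhispidulin; 7 tert-butanesulfinamide of the handedness that delivers (2R)-12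
Product: 8 (E)-N-tert-butanesulfinyl ketimine of 6
Conditions: Ti(OEt)4, THF, 75 °C, sealed tube
Reagents that add atoms: tert-butanesulfinamide 7, CC(C)(C)S(=O)N
Why: Condensation of a ketone with a sulfinamide mediated by titanium tetraethoxide, which acts as Lewis acid and water scavenger, should give the thermodynamic E ketimine with the sulfur stereocentre untouched, while the vinylogous ester carbonyl of ring C does not condense.

Step 5
Reactants: 8 (E)-N-tert-butanesulfinyl ketimine of 6; 9 2-chloroethyl trifluoromethanesulfonate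
Product: 12 N-tert-butanesulfinyl (2R)-pyrrolidine of tri-O-benzylhispidulin, via chloro ketimine 10 (not isolated), via chloro sulfinamide 11 (not isolated)
Conditions: LiN(SiMe3)2, THF, −78 °C; 9, −78 to −40 °C; NaBH4, H2O (2 vol %), −50 °C to rt; KOH (aq.), rt to 40 °C
Reagents that add atoms: 2-chloroethyl trifluoromethanesulfonate 9, ClCCOS(=O)(=O)C(F)(F)F
Why: LiN(SiMe3)2 removes a proton from the only acidic C–H of 8 (the ketimine methyl, future C3), the lithium aza-enolate is C-alkylated at the primary triflate of 9 (SN2, C3–C4 bond) to give 10 with the chloride intact at the future C5, NaBH4 reduces the C=N bond to give 11, and hydroxide deprotonates the sulfinamide N–H so that nitrogen displaces chloride (N1–C5 bond). The closest known reactions are the alpha-alkylation of metalated N-tert-butanesulfinyl ketimines and the reductive cyclisation of gamma-chloro N-sulfinyl ketimines to 2-arylpyrrolidines, run here without isolation. The pyrrolidine ring closes in the 5-exo-tet mode. The C2 stereocentre is controlled by the sulfur stereocentre: borohydride is delivered through a six-membered chelated transition state in which the sulfinyl oxygen holds the reductant, which for an E-ketimine with the aryl group as the large substituent should give the (R)-amine when the enantiomer of 7 is chosen for the required face, and any minor diastereomer of 12 should be separable. The step needs mono-C-alkylation, secured because the triflate reacts at −78 °C while the chloride is inert there (no cyclopropane closure, no second alkylation), and chemoselectivity against ring C, secured because the amide base is non-nucleophilic and NaBH4 leaves flavones untouched while it reduces the activated sulfinyl imine.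

Step 6
Reactants: 12 N-tert-butanesulfinyl (2R)-pyrrolidine of tri-O-benzylhispidulin
Product: 14 8-[(2R)-1-methylpyrrolidin-2-yl]-5,7,4'-tri-O-benzylhispidulin, via secondary amine 13 (not isolated)
Conditions: HCl (4 M in dioxane), MeOH, 0 °C; evaporate; then Et3N, aq. HCHO, NaBH(OAc)3, ClCH2CH2Cl, rt
Reagents that add atoms: formaldehyde, C=O
Why: Acidolysis of the S–N bond frees the secondary amine and reductive amination with formaldehyde should methylate it, neither operation touching C2, the benzyl ethers or the flavone.

Step 7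
Reactants: 14 8-[(2R)-1-methylpyrrolidin-2-yl]-5,7,4'-tri-O-benzylhispidulin
Product: 15 target, 8-[(2R)-1-methylpyrrolidin-2-yl]hispidulin
Conditions: H2 (1 atm), Pd/C, THF–MeOH, rt
Reagents that add atoms: none
Why: Hydrogenolysis of the three O-benzyl ethers over palladium on carbon under neutral conditions at room temperature should free the phenols without touching C2 and without the heat or acid that could epimerise the liberated ortho-hydroxybenzylamine.

Compound list
1 | hispidulin, 5,7-dihydroxy-2-(4-hydroxyphenyl)-6-methoxy-4H-chromen-4-one | COc1c(O)cc2oc(-c3ccc(O)cc3)cc(=O)c2c1O | starting material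
2 | 5,7-dihydroxy-2-(4-hydroxyphenyl)-8-iodo-6-methoxy-4H-chromen-4-one | COc1c(O)c(I)c2oc(-c3ccc(O)cc3)cc(=O)c2c1O | intermediate
3 | 5,7-bis(benzyloxy)-2-[4-(benzyloxy)phenyl]-8-iodo-6-methoxy-4H-chromen-4-one | COc1c(OCc2ccccc2)c(I)c2oc(-c3ccc(OCc4ccccc4)cc3)cc(=O)c2c1OCc1ccccc1 | intermediate
4 | tributyl(1-ethoxyvinyl)stannane | CCCC[Sn](CCCC)(CCCC)C(=C)OCC | starting material
5 | 5,7-bis(benzyloxy)-2-[4-(benzyloxy)phenyl]-8-(1-ethoxyvinyl)-6-methoxy-4H-chromen-4-one | COc1c(OCc2ccccc2)c(C(=C)OCC)c2oc(-c3ccc(OCc4ccccc4)cc3)cc(=O)c2c1OCc1ccccc1 | intermediate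
6 | 8-acetyl-5,7-bis(benzyloxy)-2-[4-(benzyloxy)phenyl]-6-methoxy-4H-chromen-4-one | COc1c(OCc2ccccc2)c(C(C)=O)c2oc(-c3ccc(OCc4ccccc4)cc3)cc(=O)c2c1OCc1ccccc1 | intermediate
7 | 2-methylpropane-2-sulfinamide (one enantiomer; hand at sulfur not drawn in 7, 8 or 10–12) | CC(C)(C)S(=O)N | starting material
8 | (E)-N-{1-[5,7-bis(benzyloxy)-2-(4-(benzyloxy)phenyl)-6-methoxy-4-oxo-4H-chromen-8-yl]ethylidene}-2-methylpropane-2-sulfinamide | COc1c(OCc2ccccc2)c(/C(C)=N/S(=O)C(C)(C)C)c2oc(-c3ccc(OCc4ccccc4)cc3)cc(=O)c2c1OCc1ccccc1 | intermediate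
9 | 2-chloroethyl trifluoromethanesulfonate | ClCCOS(=O)(=O)C(F)(F)F | starting material
10 | (E)-N-{1-[5,7-bis(benzyloxy)-2-(4-(benzyloxy)phenyl)-6-methoxy-4-oxo-4H-chromen-8-yl]-4-chlorobutylidene}-2-methylpropane-2-sulfinamide | COc1c(OCc2ccccc2)c(/C(CCCCl)=N/S(=O)C(C)(C)C)c2oc(-c3ccc(OCc4ccccc4)cc3)cc(=O)c2c1OCc1ccccc1 | intermediate
11 | N-{(1R)-1-[5,7-bis(benzyloxy)-2-(4-(benzyloxy)phenyl)-6-methoxy-4-oxo-4H-chromen-8-yl]-4-chlorobutyl}-2-methylpropane-2-sulfinamide | COc1c(OCc2ccccc2)c([C@@H](CCCCl)NS(=O)C(C)(C)C)c2oc(-c3ccc(OCc4ccccc4)cc3)cc(=O)c2c1OCc1ccccc1 | intermediate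
12 | 5,7-bis(benzyloxy)-2-[4-(benzyloxy)phenyl]-8-[(2R)-1-(tert-butylsulfinyl)pyrrolidin-2-yl]-6-methoxy-4H-chromen-4-one | COc1c(OCc2ccccc2)c([C@H]2CCCN2S(=O)C(C)(C)C)c2oc(-c3ccc(OCc4ccccc4)cc3)cc(=O)c2c1OCc1ccccc1 | intermediate
13 | 5,7-bis(benzyloxy)-2-[4-(benzyloxy)phenyl]-6-methoxy-8-[(2R)-pyrrolidin-2-yl]-4H-chromen-4-one | COc1c(OCc2ccccc2)c([C@H]2CCCN2)c2oc(-c3ccc(OCc4ccccc4)cc3)cc(=O)c2c1OCc1ccccc1 | intermediate
14 | 5,7-bis(benzyloxy)-2-[4-(benzyloxy)phenyl]-6-methoxy-8-[(2R)-1-methylpyrrolidin-2-yl]-4H-chromen-4-one | COc1c(OCc2ccccc2)c([C@H]2CCCN2C)c2oc(-c3ccc(OCc4ccccc4)cc3)cc(=O)c2c1OCc1ccccc1 | intermediate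
15 | 5,7-dihydroxy-2-(4-hydroxyphenyl)-6-methoxy-8-[(2R)-1-methylpyrrolidin-2-yl]-4H-chromen-4-one | COc1c(O)c([C@H]2CCCN2C)c2oc(-c3ccc(O)cc3)cc(=O)c2c1O | target

Total steps: 7. Longest linear sequence: 7 steps (from 1).

Steps most likely to fail

Step 5. Three processes threaten it: proton transfer between the aza-enolate and the freshly alkylated ketimine (leading to double alkylation or cyclopropane closure), conjugate addition of the aza-enolate to C2 of ring C, and eroded facial selectivity in the hydride delivery because the di-ortho-substituted aryl group is twisted out of the imine plane. The fallback sets out from ketone 6 and moves stereocontrol from the auxiliary to a catalyst. The lithium enolate of 6 (LiN(SiMe3)2, THF, −78 °C) is alkylated with 9 to the 4-chlorobutanoyl ketone F1. Excess methylamine in ethanol displaces the chloride, and the tethered amine condenses intramolecularly with the ketone to the N-methyl cyclic enamine F2. Asymmetric hydrogenation of this 2-aryl cyclic enamine ([Ir(cod)Cl]2, chiral spiro phosphoramidite ligand, I2, H2, THF, ligand enantiomer chosen for the R product) should give 14, where the route is rejoined.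

Step 4. The condensation may stall at the di-ortho-substituted, twisted aryl ketone, and the sulfinamide may decompose thermally before the ketimine forms. The fallback sets out from iodide 3 and joins the preformed ring to C8. N-Boc-pyrrolidine is lithiated enantioselectively (s-BuLi, (−)-sparteine, −78 °C) and transmetalated with ZnCl2 to the configurationally stable (S)-(1-Boc-pyrrolidin-2-yl)zinc chloride F3. Negishi coupling with 3 (Pd(OAc)2, t-Bu3P·HBF4, rt), which proceeds with retention, should give the N-Boc (R)-2-arylpyrrolidine F4. CF3CO2H in CH2Cl2 then removes the carbamate to give amine 13, which enters the reductive methylation of step 6.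

Step 7. Hydrogenolysis of the benzylic C2–N bond of the pyrrolidine, saturation of the C2–C3 double bond of ring C, or poisoning of the catalyst by the amine may compete with O-debenzylation. The fallback sets out from 14 and cleaves the ethers with a Lewis acid instead: BCl3 with pentamethylbenzene as benzyl cation scavenger, CH2Cl2, −78 °C, should give 15 without hydrogen and without a metal surface. This fallback makes no new compound (F0).

Further compounds
F1 | step 5 | 5,7-bis(benzyloxy)-2-[4-(benzyloxy)phenyl]-8-(4-chlorobutanoyl)-6-methoxy-4H-chromen-4-one | COc1c(OCc2ccccc2)c(C(=O)CCCCl)c2oc(-c3ccc(OCc4ccccc4)cc3)cc(=O)c2c1OCc1ccccc1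
F2 | step 5 | 5,7-bis(benzyloxy)-2-[4-(benzyloxy)phenyl]-6-methoxy-8-(1-methyl-4,5-dihydro-1H-pyrrol-2-yl)-4H-chromen-4-one | COc1c(OCc2ccccc2)c(C2=CCCN2C)c2oc(-c3ccc(OCc4ccccc4)cc3)cc(=O)c2c1OCc1ccccc1
F3 | step 4 | (S)-[1-(tert-butoxycarbonyl)pyrrolidin-2-yl]zinc chloride | CC(C)(C)OC(=O)N1CCC[C@@H]1[Zn]Cl
F4 | step 4 | tert-butyl (2R)-2-[5,7-bis(benzyloxy)-2-(4-(benzyloxy)phenyl)-6-methoxy-4-oxo-4H-chromen-8-yl]pyrrolidine-1-carboxylate | COc1c(OCc2ccccc2)c([C@H]2CCCN2C(=O)OC(C)(C)C)c2oc(-c3ccc(OCc4ccccc4)cc3)cc(=O)c2c1OCc1ccccc1
F0 | step 7 | none | none
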